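I began with the easiest step, one that needs no theory: adding the two columns of each reading to see what was missing from the charge.

| flask | free monomer | initiator | temperature | remark | time |
|---|---|---|---|---|---|
| blue | 2 M | 0.087 mol% | 10 °C | run made earlier |  |
| violet | 2 M | 0.61 mol% | 43 °C | run made earlier |  |
| amber | 1.2 M | 0.2 mol% | 10 °C | run made earlier |  |
| midnight | 2.0 M | 0.2 mol% | 25 °C |  | 40 min |
| summer | 2.0 M | 0.06 mol% | 25 °C |  | 40 min |
| noon | 2.0 M | 0.2 mol% | 55 °C |  | 40 min |
| autumn | 2.0 M | 0.06 mol% | −5 °C |  | 40 min |
| dawn | 2.0 M | 0.12 mol% | 40 °C |  | 40 min |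
| dusk | 1.2 M | 0.4 mol% | −5 °C |  | 40 min |

| run | time / min | monomer in chains / % | free monomer / % |
|---|---|---|---|
| blue | 10.0 | 13.3 | 86.7 |
| blue | 20.0 | 18.9 | 79.6 |
| blue | 30.0 | 25.2 | 74.6 |
| blue | 40.0 | 30.6 | 68.4 |
| blue | 50.0 | 35.8 | 63.7 |
| blue | 60.0 | 40.8 | 57.8 |
| violet | 0.833 | 30.0 | 68.9 |
| violet | 2.00 | 52.1 | 46.0 |
| violet | 4.00 | 73.6 | 23.2 |
| violet | 6.00 | 84.6 | 11.7 |
| violet | 8.00 | 90.0 | 5.7 |
| violet | 12.0 | 94.7 | 1.8 |
| amber | 5.00 | 9.8 | 89.5 |
| amber | 15.0 | 19.1 | 80.2 |
| amber | 25.0 | 27.0 | 73.3 |
| amber | 40.0 | 36.2 | 63.5 |
| amber | 60.0 | 46.2 | 51.4 |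

(readings scatter by 0.5 percentage points)

- what was read earlier has a scatter of 0.5 percentage points, one standard deviation

- the flasks by amount of monomer in chains, in percent of the free monomer charged, highest first, at 40 min (midnight / summer / noon / autumn / dawn / dusk)
- the same order at 4.0 min (midnight / summer / noon / autumn / dawn / dusk)
- the amount of monomer in chains, in percent of the free monomer charged of the flask you put first, at 40 min
- the amount of monomer in chains, in percent of the free monomer charged of the flask you put last, at 40 min

Call r the leak ratio, the monomer missing per monomer in chains (a selectivity factor turned upside down), averaged over the last 3 readings of a run. It was 4.27% in violet and 2.71% in blue, the blue value being loose since its gaps lie near the scatter of 0.5 percentage points. This looked wrong: the first-order decay constant k of free monomer, read after the first reading, was 0.00811 min⁻¹ in blue and 0.348 min⁻¹ in violet, 42.9 times larger, yet r differed by a factor of 1.58.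

Amber against blue, with the free monomer changed as well, had 1.38 times the initiator concentration and 1.24 times the k, so, as an assumption, I took k to follow the root of initiator, which is 1.17 there. Violet's initiator then accounts for a factor 2.65, leaving F = 16.2 for the heating from 10 °C to 43 °C. I supposed that the leak needs no initiator. Its rate r·k then grew 67.6 times over that span, more than the factor F of chains. So, on that supposition, the heating from blue to violet raised r, while the larger initiator charge of violet lowered it by the factor 2.65. At fixed initiator, r grew by Q = 4.18.

Scaling from violet by the root of initiator, and by F and Q spread evenly over the degrees, I got r = 8.45% and k = 0.120 min⁻¹ for dawn, and r = 12.5% and k = 0.548 min⁻¹ for noon. By that k I expected dawn to keep 0.832% of its free monomer at 40 min, so I put chains in these two flasks near the consumed part divided by 1 + r. I reckoned 91.4% for dawn and 88.9% for noon, which puts dawn above noon, though the larger k of noon put noon ahead of dawn at 4.0 min in my reckoning.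

The forecast differed, giving noon > dawn > midnight > summer > dusk > autumn at 40 min with 96.3% and 10.7%, and noon > dawn > midnight > summer > dusk > autumn at 4.0 min, in its words: “Noon and dawn both reach the plateau”.

The flasks gave dawn > noon > midnight > summer > dusk > autumn, with dawn 90.2%, noon 85.4% and autumn 11.2%, and noon > dawn > midnight > summer > dusk > autumn at 4.0 min.

    free monomer + initiator → living end + monomer in chains (k = 3.70 M⁻¹ min⁻¹, Ea = 57.0 kJ mol⁻¹)
    free monomer + living end → monomer in chains + living end, rate k2*[living end]*[free monomer] (k = 74.0 M⁻¹ min⁻¹, Ea = 46.0 kJ mol⁻¹)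
    2 living end ⇌ resting dimer (K = 4600 M⁻¹, k = 810 M⁻¹ min⁻¹, Ea = 42.0 kJ mol⁻¹, ΔH = −30.0 kJ mol⁻¹)
    free monomer → uncatalysed product (k = 0.00140 min⁻¹, Ea = 107 kJ mol⁻¹)
    (constants at 25 °C)

The missing monomer is the uncatalysed product. At 40 min dawn held 8.93% of it against 90.2% in chains, so the r of dawn at that time was 9.90%, above my 8.45%. A neighbour of dawn was charged with 0.48 mol% of initiator, 4.00 times as much. The root of initiator takes the r of dawn to 4.95%, which by my reckoning puts the chains of that neighbour near 95.3%. That neighbour ended with 0.0062% of free monomer, 4.23% of uncatalysed product and 95.8% in chains.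

The runs were computed on assumed constants; noise was put on by code.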